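**Retrosynthetic overview**
1. The target comes from its 5,7,4'-tri-O-benzyl ether by hydrogenolysis in the last step.
2. Key disconnection C4–C4a: ring C is closed last by intramolecular Friedel–Crafts acylation of a (Z)-3-aryloxy-3-arylacrylic acid. The feature used is that C5, C6, C7 and C8 of ring A all carry substituents, so C4a is the only C–H of ring A and lies ortho to O1, the one place an acyl carbon tethered through O1–C2=C3 can reach.
3. O1–C2: oxa-Michael addition of the ring A phenol to ethyl 3-[4-(benzyloxy)phenyl]propiolate, with ring B brought in by Sonogashira coupling.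
4. C8–pyrrolidine C2: an aryl Grignard reagent adds to the (R)-N-tert-butanesulfinyl imine of 4-chlorobutanal and sets the single stereocentre; the pyrrolidine is closed by N-alkylation and then N-methylated.
5. Ring order: ring A (from 4-O-methylgallic acid, carboxyl site turned into O1 by a Dakin-type oxidation), pyrrolidine ring, ring B attached, ring C last.

Key step: step 14

Remark on the chemistry: the oxa-Michael adduct is taken as the Z isomer (O1 cis to the carboxyl carbon); the facial sense of the sulfinimine addition is taken from the chelated six-membered transition-state model; 4-chlorobutanal is taken as a commercial aldehyde (otherwise made fresh by oxidation of 4-chlorobutan-1-ol).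

**Route**

Step 1
Reactants: 1 4-O-methylgallic acid (3,5-dihydroxy-4-methoxybenzoic acid)
Product: 2 benzyl 3,5-bis(benzyloxy)-4-methoxybenzoate
Conditions: BnBr (3.3 equiv), K2CO3, DMF, 60 °C
Reagents that add atoms: benzyl bromide, BrCc1ccccc1
Why: Williamson O-benzylation of both phenols with concurrent alkylation of the carboxylate is a routine exhaustive benzylation, and the ester benzyl group is shed again in step 2.

Step 2
Reactants: 2 benzyl 3,5-bis(benzyloxy)-4-methoxybenzoate
Product: 3 [3,5-bis(benzyloxy)-4-methoxyphenyl]methanol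
Conditions: LiAlH4, THF, 0 °C → rt
Reagents that add atoms: none
Why: Hydride reduction of the benzoate ester to the primary alcohol leaves aryl benzyl and methyl ethers untouched.

Step 3
Reactants: 3 [3,5-bis(benzyloxy)-4-methoxyphenyl]methanol
Product: 4 3,5-bis(benzyloxy)-4-methoxybenzaldehyde
Conditions: MnO2 (activated), CH2Cl2, rt
Reagents that add atoms: none
Why: MnO2 oxidation is selective for benzylic alcohols and stops at the aldehyde.

Step 4
Reactants: 4 3,5-bis(benzyloxy)-4-methoxybenzaldehyde
Product: 6 3,5-bis(benzyloxy)-4-methoxyphenol, via aryl formate 5 (not isolated)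
Conditions: mCPBA, CH2Cl2, 0 °C → rt; then K2CO3 (cat.), MeOH, rt
Reagents that add atoms: 3-chloroperoxybenzoic acid (mCPBA), OOC(=O)c1cccc(Cl)c1
Why: Baeyer–Villiger oxidation (Dakin-type), in which the electron-rich aryl group with its para methoxy group migrates in preference to hydrogen, followed by methanolysis of the formate, turns the former carboxyl position into the oxygen that becomes O1 and gives a phenol whose two free ring positions are equivalent.

Step 5
Reactants: 6 3,5-bis(benzyloxy)-4-methoxyphenol
Product: 7 1,3-bis(benzyloxy)-2-methoxy-5-(methoxymethoxy)benzene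
Conditions: NaH, MOMCl, DMF, 0 °C → rt
Reagents that add atoms: chloromethyl methyl ether, COCCl
Why: O-alkylation of the sodium phenoxide gives a MOM acetal that survives organolithium chemistry, is distinct from the benzyl ethers and is removed by acid in step 9.

Step 6
Reactants: 7 1,3-bis(benzyloxy)-2-methoxy-5-(methoxymethoxy)benzene
Product: 8 1,3-bis(benzyloxy)-4-bromo-2-methoxy-5-(methoxymethoxy)benzene
Conditions: NBS (1.0 equiv), MeCN, −20 → 0 °C
Reagents that add atoms: N-bromosuccinimide, O=C1CCC(=O)N1Br
Why: Electrophilic aromatic bromination of the tetraoxygenated ring is fast, and because the two ring C–H positions are related by symmetry one equivalent of NBS can give only one monobromide, with bromine between the MOM ether and a benzyl ether.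

Step 7
Reactants: 9 (R)-2-methylpropane-2-sulfinamide; 10 4-chlorobutanal
Product: 11 (R)-N-[(1E)-4-chlorobutylidene]-2-methylpropane-2-sulfinamide
Conditions: CuSO4 (anhydrous), CH2Cl2, rt
Reagents that add atoms: none
Why: Dehydrative condensation of a sulfinamide with an aldehyde gives the E N-sulfinyl aldimine without epimerising sulfur or touching the alkyl chloride.

Step 8
Reactants: 8 1,3-bis(benzyloxy)-4-bromo-2-methoxy-5-(methoxymethoxy)benzene; 11 (R)-N-[(1E)-4-chlorobutylidene]-2-methylpropane-2-sulfinamide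
Product: 14 (R)-N-{(1R)-1-[2,4-bis(benzyloxy)-3-methoxy-6-(methoxymethoxy)phenyl]-4-chlorobutyl}-2-methylpropane-2-sulfinamide, via aryllithium 12 (not isolated), via arylmagnesium bromide 13 (not isolated)
Conditions: n-BuLi, THF, −78 °C; MgBr2·OEt2, −78 °C; then 11, CH2Cl2, −78 → −30 °C; H2O
Reagents that add atoms: none
Why: Bromine–lithium exchange, transmetalation to magnesium and 1,2-addition of the aryl Grignard reagent to the N-tert-butanesulfinyl aldimine through a six-membered chair transition state with magnesium bound to the sulfinyl oxygen should transfer the aryl group to the face that gives the R carbon centre under control of the (R)-sulfur auxiliary, and the minor diastereomer is removed by chromatography so that a single stereoisomer is carried on.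

Step 9
Reactants: 14 (R)-N-{(1R)-1-[2,4-bis(benzyloxy)-3-methoxy-6-(methoxymethoxy)phenyl]-4-chlorobutyl}-2-methylpropane-2-sulfinamide
Product: 16 3,5-bis(benzyloxy)-4-methoxy-2-[(2R)-pyrrolidin-2-yl]phenol, via amino chloride 15 (not isolated)
Conditions: HCl (4 M in dioxane), MeOH, rt; concentrate; then K2CO3, MeCN/H2O, rt
Reagents that add atoms: none
Why: Acid methanolysis cleaves the N-sulfinyl group and the MOM acetal together, and on neutralisation the free primary amine closes the pyrrolidine by 5-exo-tet SN2 displacement of the primary chloride, which leaves the benzylic stereocentre untouched.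

Step 10
Reactants: 16 3,5-bis(benzyloxy)-4-methoxy-2-[(2R)-pyrrolidin-2-yl]phenol
Product: 18 3,5-bis(benzyloxy)-4-methoxy-2-[(2R)-1-methylpyrrolidin-2-yl]phenol, via iminium ion 17 (not isolated)
Conditions: CH2O (37% aq., 1.1 equiv), NaBH(OAc)3, ClCH2CH2Cl, 0 °C → rt
Reagents that add atoms: formaldehyde, C=O
Why: Reductive amination, in which the secondary amine condenses with formaldehyde to the iminium ion (in equilibrium with its cyclic N,O-acetal with the neighbouring phenol) and NaBH(OAc)3 reduces it to the N-methyl amine at or below room temperature without affecting the stereocentre.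

Step 11
Reactants: 19 1-(benzyloxy)-4-iodobenzene; 20 ethyl propiolate
Product: 21 ethyl 3-[4-(benzyloxy)phenyl]prop-2-ynoate
Conditions: PdCl2(PPh3)2 (2 mol %), CuI (4 mol %), K2CO3, THF, 65 °C
Reagents that add atoms: none
Why: Sonogashira coupling of an aryl iodide with the terminal alkyne, run with an inorganic base so that no amine adds to the propiolate.

Step 12
Reactants: 18 3,5-bis(benzyloxy)-4-methoxy-2-[(2R)-1-methylpyrrolidin-2-yl]phenol; 21 ethyl 3-[4-(benzyloxy)phenyl]prop-2-ynoate
Product: 22 ethyl (2Z)-3-[4-(benzyloxy)phenyl]-3-{3,5-bis(benzyloxy)-4-methoxy-2-[(2R)-1-methylpyrrolidin-2-yl]phenoxy}prop-2-enoate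
Conditions: Cs2CO3 (0.5 equiv), DMF, 50 °C
Reagents that add atoms: none
Why: Base-mediated oxa-Michael addition of the phenoxide to the β-carbon of the arylpropiolate with anti protonation should give the Z enol ether and so form the O1–C2 bond; an E isomer, if formed, need not be separated because both converge under the acid of step 14, and the mild temperature protects the benzylic amine centre.

Step 13
Reactants: 22 ethyl (2Z)-3-[4-(benzyloxy)phenyl]-3-{3,5-bis(benzyloxy)-4-methoxy-2-[(2R)-1-methylpyrrolidin-2-yl]phenoxy}prop-2-enoate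
Product: 23 (2Z)-3-[4-(benzyloxy)phenyl]-3-{3,5-bis(benzyloxy)-4-methoxy-2-[(2R)-1-methylpyrrolidin-2-yl]phenoxy}prop-2-enoic acid
Conditions: LiOH, THF/MeOH/H2O, rt; then 1 M HCl to pH 6
Reagents that add atoms: lithium hydroxide, [Li+].[OH-]
Why: Saponification of the ethyl ester at room temperature, with isolation of the amino acid at its isoelectric point, is compatible with the vinylogous carbonate, the benzyl ethers and the amine.

Step 14
Reactants: 23 (2Z)-3-[4-(benzyloxy)phenyl]-3-{3,5-bis(benzyloxy)-4-methoxy-2-[(2R)-1-methylpyrrolidin-2-yl]phenoxy}prop-2-enoic acid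
Product: 25 5,7-bis(benzyloxy)-2-[4-(benzyloxy)phenyl]-6-methoxy-8-[(2R)-1-methylpyrrolidin-2-yl]-4H-chromen-4-one, via mixed anhydride 24 (not isolated)
Conditions: TFA (10 equiv), CH2Cl2, 0 °C; then (CF3CO)2O (1.5 equiv), 0 °C → rt; aq. NaHCO3
Reagents that add atoms: none
Why: Intramolecular Friedel–Crafts acylation: with the amine locked as its trifluoroacetate salt, TFAA turns the carboxylic acid into mixed anhydride 24, whose acyl carbon (an acylium equivalent) is attacked by C4a, which is activated by O1 and O5 (ortho) and O7 (para), and loss of the C4a proton gives the chromone carbonyl. The closest known reaction type is the acid-mediated cyclisation of 3-aryloxycinnamic acids, obtained from phenols and arylpropiolates, to flavones. Ring C closes as a six-membered ring by attack of the arene on the exocyclic acyl C=O (6-exo-trig at the anhydride carbonyl), forming only the C4–C4a bond. No stereocentre is created, and the existing pyrrolidine C2 centre is shielded because the ammonium ion cannot be N-acylated and disfavours ionisation of the benzylic C–N bond. The step needs site selectivity, secured by the substrate since C5, C6, C7 and C8 are substituted and C4a is the only ring A C–H, chemoselectivity over indenone formation on the less electron-rich 2-aryl ring, and the Z geometry, which is replenished because E and Z enol ethers interconvert by reversible protonation at C3 in TFA. TFAA is kept near stoichiometric and the temperature low to hold back intermolecular trifluoroacetylation of C4a and benzyl loss, and a benzyl ether cleaved here would be harmless because all three fall in step 15.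

Step 15
Reactants: 25 5,7-bis(benzyloxy)-2-[4-(benzyloxy)phenyl]-6-methoxy-8-[(2R)-1-methylpyrrolidin-2-yl]-4H-chromen-4-one
Product: 26 5,7-dihydroxy-2-(4-hydroxyphenyl)-6-methoxy-8-[(2R)-1-methylpyrrolidin-2-yl]-4H-chromen-4-one
Conditions: H2 (1 atm), 10% Pd/C, THF/MeOH, rt
Reagents that add atoms: none
Why: Catalytic hydrogenolysis of the three aryl benzyl ethers under neutral conditions at room temperature should be much faster than hydrogenolysis of the hindered, unprotonated benzylic C–N bond or reduction of the chromone C2=C3 bond, so the reaction is stopped after uptake of three equivalents of hydrogen and the stereocentre is not exposed to acid, base or heat.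

**Compound list**
1 | 4-O-methylgallic acid (3,5-dihydroxy-4-methoxybenzoic acid) | COc1c(O)cc(C(=O)O)cc1O | starting material
2 | benzyl 3,5-bis(benzyloxy)-4-methoxybenzoate | COc1c(OCc2ccccc2)cc(C(=O)OCc2ccccc2)cc1OCc1ccccc1 | intermediate
3 | [3,5-bis(benzyloxy)-4-methoxyphenyl]methanol | COc1c(OCc2ccccc2)cc(CO)cc1OCc1ccccc1 | intermediate
4 | 3,5-bis(benzyloxy)-4-methoxybenzaldehyde | COc1c(OCc2ccccc2)cc(C=O)cc1OCc1ccccc1 | intermediate
5 | 3,5-bis(benzyloxy)-4-methoxyphenyl formate | COc1c(OCc2ccccc2)cc(OC=O)cc1OCc1ccccc1 | intermediate (not isolated)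
6 | 3,5-bis(benzyloxy)-4-methoxyphenol | COc1c(OCc2ccccc2)cc(O)cc1OCc1ccccc1 | intermediate
7 | 1,3-bis(benzyloxy)-2-methoxy-5-(methoxymethoxy)benzene | COCOc1cc(OCc2ccccc2)c(OC)c(OCc2ccccc2)c1 | intermediate
8 | 1,3-bis(benzyloxy)-4-bromo-2-methoxy-5-(methoxymethoxy)benzene | COCOc1cc(OCc2ccccc2)c(OC)c(OCc2ccccc2)c1Br | intermediate
9 | (R)-2-methylpropane-2-sulfinamide | CC(C)(C)[S@@](=O)N | starting material
10 | 4-chlorobutanal | O=CCCCCl | starting material
11 | (R)-N-[(1E)-4-chlorobutylidene]-2-methylpropane-2-sulfinamide | CC(C)(C)[S@@](=O)/N=C/CCCCl | intermediate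
12 | [2,4-bis(benzyloxy)-3-methoxy-6-(methoxymethoxy)phenyl]lithium | [Li]c1c(OCOC)cc(OCc2ccccc2)c(OC)c1OCc1ccccc1 | intermediate (not isolated)
13 | [2,4-bis(benzyloxy)-3-methoxy-6-(methoxymethoxy)phenyl]magnesium bromide | Br[Mg]c1c(OCOC)cc(OCc2ccccc2)c(OC)c1OCc1ccccc1 | intermediate (not isolated)
14 | (R)-N-{(1R)-1-[2,4-bis(benzyloxy)-3-methoxy-6-(methoxymethoxy)phenyl]-4-chlorobutyl}-2-methylpropane-2-sulfinamide | CC(C)(C)[S@@](=O)N[C@H](CCCCl)c1c(OCOC)cc(OCc2ccccc2)c(OC)c1OCc1ccccc1 | intermediate
15 | 2-[(1R)-1-amino-4-chlorobutyl]-3,5-bis(benzyloxy)-4-methoxyphenol (present as its hydrochloride) | COc1c(OCc2ccccc2)cc(O)c([C@H](N)CCCCl)c1OCc1ccccc1 | intermediate (not isolated)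
16 | 3,5-bis(benzyloxy)-4-methoxy-2-[(2R)-pyrrolidin-2-yl]phenol | COc1c(OCc2ccccc2)cc(O)c([C@H]2CCCN2)c1OCc1ccccc1 | intermediate
17 | (2R)-2-[2,4-bis(benzyloxy)-6-hydroxy-3-methoxyphenyl]-1-methylidenepyrrolidin-1-ium | COc1c(OCc2ccccc2)cc(O)c([C@H]2CCC[N+]2=C)c1OCc1ccccc1 | intermediate (not isolated)
18 | 3,5-bis(benzyloxy)-4-methoxy-2-[(2R)-1-methylpyrrolidin-2-yl]phenol | COc1c(OCc2ccccc2)cc(O)c([C@H]2CCCN2C)c1OCc1ccccc1 | intermediate
19 | 1-(benzyloxy)-4-iodobenzene | Ic1ccc(OCc2ccccc2)cc1 | starting material
20 | ethyl propiolate | C#CC(=O)OCC | starting material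
21 | ethyl 3-[4-(benzyloxy)phenyl]prop-2-ynoate | CCOC(=O)C#Cc1ccc(OCc2ccccc2)cc1 | intermediate
22 | ethyl (2Z)-3-[4-(benzyloxy)phenyl]-3-{3,5-bis(benzyloxy)-4-methoxy-2-[(2R)-1-methylpyrrolidin-2-yl]phenoxy}prop-2-enoate | CCOC(=O)/C=C(\Oc1cc(OCc2ccccc2)c(OC)c(OCc2ccccc2)c1[C@H]1CCCN1C)c1ccc(OCc2ccccc2)cc1 | intermediate
23 | (2Z)-3-[4-(benzyloxy)phenyl]-3-{3,5-bis(benzyloxy)-4-methoxy-2-[(2R)-1-methylpyrrolidin-2-yl]phenoxy}prop-2-enoic acid | COc1c(OCc2ccccc2)cc(O/C(=C\C(=O)O)c2ccc(OCc3ccccc3)cc2)c([C@H]2CCCN2C)c1OCc1ccccc1 | intermediate (key-step precursor)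
24 | mixed anhydride of acid 23 with trifluoroacetic acid | COc1c(OCc2ccccc2)cc(O/C(=C\C(=O)OC(=O)C(F)(F)F)c2ccc(OCc3ccccc3)cc2)c([C@H]2CCCN2C)c1OCc1ccccc1 | intermediate (not isolated)
25 | 5,7-bis(benzyloxy)-2-[4-(benzyloxy)phenyl]-6-methoxy-8-[(2R)-1-methylpyrrolidin-2-yl]-4H-chromen-4-one | COc1c(OCc2ccccc2)c([C@H]2CCCN2C)c2oc(-c3ccc(OCc4ccccc4)cc3)cc(=O)c2c1OCc1ccccc1 | intermediate (key-step product)
26 | 5,7-dihydroxy-2-(4-hydroxyphenyl)-6-methoxy-8-[(2R)-1-methylpyrrolidin-2-yl]-4H-chromen-4-one | COc1c(O)c([C@H]2CCCN2C)c2oc(-c3ccc(O)cc3)cc(=O)c2c1O | target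

**Step count**
Total: 15 steps. Longest linear sequence: 13 steps (steps 1–6, 8–10, 12–15).

**Steps most likely to fail**

1. Step 14 (ring C closure). The vinylogous-carbonate-type mixed anhydride may be too weak an electrophile, so that acylation stalls. Alternatively TFAA may trifluoroacetylate C4a intermolecularly, or acid may move a benzyl group from oxygen to carbon. Incomplete N-protonation could also allow N-acylation and opening of the pyrrolidine at the benzylic C–N bond. The fallback builds ring C by the Baker–Venkataraman sequence, setting out from phenol 18. Friedel–Crafts C-acetylation at the one free ring carbon (Ac2O, BF3·OEt2) should give 1-{4,6-bis(benzyloxy)-2-hydroxy-5-methoxy-3-[(2R)-1-methylpyrrolidin-2-yl]phenyl}ethan-1-one F1. O-Aroylation with 4-(benzyloxy)benzoyl chloride in pyridine gives 2-acetyl-3,5-bis(benzyloxy)-4-methoxy-6-[(2R)-1-methylpyrrolidin-2-yl]phenyl 4-(benzyloxy)benzoate F2. Base-induced acyl migration (KOt-Bu, THF) gives 1-{4,6-bis(benzyloxy)-2-hydroxy-5-methoxy-3-[(2R)-1-methylpyrrolidin-2-yl]phenyl}-3-[4-(benzyloxy)phenyl]propane-1,3-dione F3. Acid cyclodehydration (cat. TsOH, toluene, moderate temperature) comes back to the route at flavone 25.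

2. Step 8 (aryl Grignard addition to the sulfinyl imine). Addition of the di-ortho-substituted aryl nucleophile may be slow, so that α-deprotonation of the aldimine competes. Facial selectivity may also erode if the ortho alkoxy groups compete with the sulfinyl oxygen for magnesium; the configuration of 14 should therefore be confirmed before going on. The fallback forms the aryl–pyrrolidine bond by cross-coupling, setting out from bromide 8. Commercial N-Boc-pyrrolidine is lithiated with s-BuLi/(−)-sparteine (TBME, −78 °C), transmetalated with ZnCl2 and coupled with 8 in a Negishi reaction (Pd(OAc)2, t-Bu3P·HBF4, rt) to give tert-butyl (2R)-2-[2,4-bis(benzyloxy)-3-methoxy-6-(methoxymethoxy)phenyl]pyrrolidine-1-carboxylate F4. LiAlH4 in THF at reflux reduces the carbamate to (2R)-2-[2,4-bis(benzyloxy)-3-methoxy-6-(methoxymethoxy)phenyl]-1-methylpyrrolidine F5. HCl in MeOH removes the MOM group and the sequence comes back to the route at phenol 18.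

3. Step 12 (oxa-Michael addition). O-Addition of the hindered phenoxide to the electron-rich arylpropiolate may be sluggish. Forcing it by heat risks racemisation of the ortho-hydroxy benzylic amine through reversible ring opening, and C-attack by the electron-rich ring instead of O-attack. The fallback uses a more electrophilic ynal that reacts at or below room temperature, setting out from iodide 19. Sonogashira coupling with propargyl alcohol (PdCl2(PPh3)2, CuI, Et3N) gives 3-[4-(benzyloxy)phenyl]prop-2-yn-1-ol F6, and MnO2 oxidation gives 3-[4-(benzyloxy)phenyl]prop-2-ynal F7. Phenol 18 adds to it (cat. DABCO, MeCN, 0 °C → rt) to give (2Z)-3-[4-(benzyloxy)phenyl]-3-{3,5-bis(benzyloxy)-4-methoxy-2-[(2R)-1-methylpyrrolidin-2-yl]phenoxy}prop-2-enal F8. Pinnick oxidation (NaClO2, NaH2PO4, 2-methylbut-2-ene, t-BuOH/H2O) comes back to the route at acid 23, bypassing 21 and 22.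

**Further compounds**
F1 | step 14 | 1-{4,6-bis(benzyloxy)-2-hydroxy-5-methoxy-3-[(2R)-1-methylpyrrolidin-2-yl]phenyl}ethan-1-one | CC(=O)c1c(O)c([C@H]2CCCN2C)c(OCc2ccccc2)c(OC)c1OCc1ccccc1
F2 | step 14 | 2-acetyl-3,5-bis(benzyloxy)-4-methoxy-6-[(2R)-1-methylpyrrolidin-2-yl]phenyl 4-(benzyloxy)benzoate | CC(=O)c1c(OC(=O)c2ccc(OCc3ccccc3)cc2)c([C@H]2CCCN2C)c(OCc2ccccc2)c(OC)c1OCc1ccccc1
F3 | step 14 | 1-{4,6-bis(benzyloxy)-2-hydroxy-5-methoxy-3-[(2R)-1-methylpyrrolidin-2-yl]phenyl}-3-[4-(benzyloxy)phenyl]propane-1,3-dione | O=C(CC(=O)c1ccc(OCc2ccccc2)cc1)c1c(O)c([C@H]2CCCN2C)c(OCc2ccccc2)c(OC)c1OCc1ccccc1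
F4 | step 8 | tert-butyl (2R)-2-[2,4-bis(benzyloxy)-3-methoxy-6-(methoxymethoxy)phenyl]pyrrolidine-1-carboxylate | CC(C)(C)OC(=O)N1CCC[C@@H]1c1c(OCOC)cc(OCc2ccccc2)c(OC)c1OCc1ccccc1
F5 | step 8 | (2R)-2-[2,4-bis(benzyloxy)-3-methoxy-6-(methoxymethoxy)phenyl]-1-methylpyrrolidine | CN1CCC[C@@H]1c1c(OCOC)cc(OCc2ccccc2)c(OC)c1OCc1ccccc1
F6 | step 12 | 3-[4-(benzyloxy)phenyl]prop-2-yn-1-ol | OCC#Cc1ccc(OCc2ccccc2)cc1
F7 | step 12 | 3-[4-(benzyloxy)phenyl]prop-2-ynal | O=CC#Cc1ccc(OCc2ccccc2)cc1
F8 | step 12 | (2Z)-3-[4-(benzyloxy)phenyl]-3-{3,5-bis(benzyloxy)-4-methoxy-2-[(2R)-1-methylpyrrolidin-2-yl]phenoxy}prop-2-enal | O=C/C=C(\Oc1cc(OCc2ccccc2)c(OC)c(OCc2ccccc2)c1[C@H]1CCCN1C)c1ccc(OCc2ccccc2)cc1
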